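Slowness is what this reckoning turns on: blue, with 10 mM of Ja on 0.18 mM of Jb, read 85.9 % of the Ja charged at its last reading, while ochre, with 6.9 mM of Ja on 0.25 mM of Jb, read 90.2 %.

| setting | ochre | violet | teal | blue | Friday's | Wednesday's |
|---|---|---|---|---|---|---|
| Ja | 6.9 mM | 7.1 mM | 8.7 mM | 10 mM | 6.0 mM | 10 mM |
| Jd | 3 mM | 3 mM | 3 mM | 3 mM | 3.00 mM | 3.00 mM |
| Jb | 0.25 mM | 0.25 mM | 0.25 mM | 0.18 mM | 0.080 mM | 0.25 mM |
| remark | run made earlier | run made earlier | run made earlier | run made earlier |  |  |
| time |  |  |  |  | 10 h | 10 h |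

- ochre (time / h: Jc / %): 0.500: 31.0; 1.00: 57.6; 2.00: 85.1; 4.00: 89.8; 8.00: 90.2
- violet (time / h: Jc / %): 0.667: 39.9; 2.00: 84.4; 3.00: 89.3; 5.00: 89.6; 8.00: 89.6
- teal (time / h: Jc / %): 0.667: 34.2; 2.00: 79.2; 3.00: 87.3; 5.00: 89.2; 8.00: 89.8
- blue (time / h: Jc / %): 0.500: 16.3; 1.00: 33.0; 2.00: 60.1; 4.00: 84.1; 8.00: 85.9

(standard deviation of a reading: 0.5 percentage points)

1. the winner by amount of Jc, in percent of the Ja charged; "neither" if no more than 2 percentage points parts them (Friday's / Wednesday's / neither)
2. how much Jc is there at the end, in percent of the Ja charged: Friday's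
3. how much Jc is there at the end, in percent of the Ja charged: Wednesday's

- candidate steps: Ja + Jd -> Jf; Je <-> Jb + Jc; Ja + Jb -> Je

The runs end on plateaus under 100 %, and the candidate steps offer two places for the missing part: Jf, made from Ja and Jd, and Je, which holds Jc on the catalyst. Ja leaks for as long as it stands, and at a steady pace it stands for a time proportional to c(Ja)/c(Jb) at a mean level proportional to c(Ja). The amount to reckon with is therefore the leak load, c(Ja)²/c(Jb): 450 mM for Friday's, more than 400 mM for Wednesday's.

Time matters little. Blue's first reading gives a pace of 18.1 h⁻¹ per Jb, so at that steady pace Friday's charge needs about 4.14 h, shorter than the 10 h allowed. The charge of Jd matches the runs at 3.00 mM, so it sits inside the line drawn through them. The slope of that line does matter: missing Ja per unit of load counts 1.67 times as much in Friday's percentage as in Wednesday's, since Friday's charge is smaller.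

From ochre to blue, missing Ja rises from 0.676 mM to 1.41 mM as the load rises from 190 mM to 556 mM. This gives the leak yield, the Ja missing per unit of load, 0.00201, on top of a base of 0.293 mM. Teal, read on the same line, should lack 0.902 mM and lacks 0.887 mM. My reckoning is therefore 89.0 % for Wednesday's and 80.0 % for Friday's.

The forecast, which put the shortfall down to “Ja leaking away through Jd, plus a small amount of Jc held as Je”, named Wednesday's, with 89.2 % (87.5 % to 90.5 %) and, a little above my figure, 81 % for Friday's (77 % to 85 %). The flasks give 88.5 % for Wednesday's and 80.4 % for Friday's, so Wednesday's wins.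

    Ja + Jd → Jf (k = 39.8 M⁻¹ h⁻¹)
    Je ⇌ Jb + Jc (K = 0.0105 M, k = 22.4 h⁻¹)
    Ja + Jb → Je (k = 16200 M⁻¹ h⁻¹)

In Wednesday's at 0.957 h, Ja has a half-life of 7.6 h by the step to Jf, far longer than the 1.9 min forward half-life of Je. Ja, the limiting reagent, stands at 0 % at the end of Wednesday's, with Jf at 10.3 %. Wednesday's lacks 1.15 mM against 1.10 mM from the leak yield, and Friday's lacks 1.18 mM against 1.20 mM. The neighbour with 2.5 mM of Ja has a load of 25.0 mM, below ochre's, and there the line gives 86.3 % where the flask gives 93.0 %.

The numbers in the tables are simulated on assumed constants; scatter was added.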